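Amounts first: every new flask held 2.5 M of substrate, a heavier charge than either earlier run, and each was read at 3.0 h.

| setting | north-east | east | violet | teal | blue | grey |
|---|---|---|---|---|---|---|
| substrate | 1.2 M | 1.9 M | 2.5 M | 2.5 M | 2.5 M | 2.5 M |
| temperature | −10 °C | 32 °C | 70 °C | −5 °C | 20 °C | 45 °C |
| remark | run made earlier | run made earlier |  |  |  |  |
| time |  |  | 3.0 h | 3.0 h | 3.0 h | 3.0 h |

| run | time / h | target / % | side product / % |
|---|---|---|---|
| north-east | 12.0 | 10.1 | 6.3 |
| north-east | 25.0 | 16.4 | 22.3 |
| north-east | 48.0 | 20.0 | 43.4 |
| north-east | 96.0 | 20.6 | 66.2 |
| north-east | 192 | 22.5 | 74.6 |
| east | 4.00 | 32.4 | 62.7 |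
| east | 8.00 | 31.6 | 63.8 |
| east | 12.0 | 30.8 | 64.7 |
| east | 20.0 | 32.2 | 63.8 |
| east | 25.0 | 30.9 | 65.1 |

(each reading ± 1 percentage point)

- in percentages every species weighs as the substrate in it: one side product counts as two
- steps under discussion: substrate -> target; substrate + target -> side product; target <-> isomer of the product

- the best flask by share of target in all that became target or side product or isomer of the product; "all alike" if 1.5 percentage points covers them all (violet / teal / blue / grey / all alike)
- share of target in all that became target or side product or isomer of the product, violet
- share of target in all that became target or side product or isomer of the product, teal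
- share of target in all that became target or side product or isomer of the product, blue
- share of target in all that became target or side product or isomer of the product, grey

I laid out the time scales, fastest first. The east run at 32 °C was over by 4.00 h: target and side product stood flat, with a steady 4.90% unaccounted for, which I took as isomer of the product. The north-east run at −10 °C was far slower: its first reading implied a making time of 90.6 h. Teal belonged on this slow rung, with 3.0 h much shorter than that time, so I expected teal to be read while target was still building.

I compared rates at one moment. Both steps run first order in substrate, so substrate cancels, and target made over target used equals k1/k2 divided by the target concentration. That ratio falls as target builds. Between 12.0 h and 25.0 h the north-east run used 8.00% of target while making 14.3%, at a mean target of 0.159 M. That gave 0.284 M for the target concentration at which making and using balance, the break-even level (k1/k2 is the selectivity factor). Target in that run later stalled near 0.270 M.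

Starting from no target, made over used averages about 2 times the end ratio, and the share is (made − used)/(made + used). For teal I guessed that its warmer bath doubled the making rate, which gave 6.62% made, or 0.166 M. Counting all of it as still standing, the mean ratio was 3.43 and the share 54.9%, a low-side figure.

The forecast also put teal first, but higher, at 72%, with violet 37%, grey 30% and blue 25%: “Teal wins because it is barely converted”.

The flasks gave teal first at 61.5%, then violet 41.8%, grey 32.3% and blue 22.8%.

    substrate → target (k = 0.759 h⁻¹, Ea = 86.0 kJ mol⁻¹)
    substrate + target → side product (k = 1.16 L mol⁻¹ h⁻¹, Ea = 70.0 kJ mol⁻¹)
    target ⇌ isomer of the product (K = 0.110, k = 0.0932 h⁻¹, Ea = 103 kJ mol⁻¹, ΔH = 0 kJ mol⁻¹)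
    (constants at 20 °C)

Teal's share was a point on a falling ratio: it stood at 61.5% at 3.0 h and at 17.2% at 30.0 h, a drop due to the later hour. At 3.0 h teal held 6.15% target, or 0.154 M; the break-even of 0.284 M, read at −10 °C and carried unchanged to teal's −5 °C, gave a reckoned mean ratio of 3.70 and a reckoned share of 57.4%, below the 61.5% teal gave. Teal read at 5.0 h held 8.47% target, so the same carried break-even gave a reckoned mean ratio of 2.69 and a reckoned share of 45.8%, where that flask gave 48.6%.

The earlier runs and the new flask come from a simulation for substances that don't exist; the scatter is artificial.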